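**Structural features**

The target is a 3,8''-linked biflavanone. An upper 5,7,3',4'-tetrahydroxyflavanone (phloroglucinol ring A, catechol ring B, pyranone ring C with O1, C2, C3, C4) is bonded through C3 to C8'' of a lower 5'',7'',4'''-trihydroxyflavanone (phloroglucinol ring D, phenol ring E, pyranone ring F with O1'', C2'', C3'', C4''). C2 (R) and C3 (S) are adjacent and trans, with rings B and D both equatorial on ring C. C2'' (R) lies beyond the hindered C3–C8'' axis and O1'', so no relay from the upper pair can be expected, and both 2-aryl groups point to the face opposite to that of the common (2S)-flavanones.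

Several groups are fragile:
- Each pyranone opens under base by a retro-oxa-Michael reaction, which erases C2 and C2''. This is faster once 4'-OH and 4'''-OH are free.
- H-3 is acidic, although the trans isomer is the stable one.
- The catechol is easily oxidised.
- 7''-OH can condense with C4=O to a benzofuran in strong acid.

The real difficulty is the C3–C8'' bond. It is a C(sp3)–C(sp2) bond whose aryl end is flanked by O1'' and 7''-OH. Both of its ends are natural nucleophiles (C3 an enol carbon, C8'' a phloroglucinol carbon). It must also be made at C8'' and not C6'', with absolute control at C2/C3.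

The key step exploits two features. C3 is vicinal to C4, the benzylic carbon of ring A, which at the flavan oxidation level is the best cation site of a flavonoid and the natural electrophilic partner of a phloroglucinol C8. Ring D carries oxygen on both ortho carbons (C7'', C8a'') and on the para carbon (C5''), so it is an aryl group of very high migratory aptitude. Ring D is therefore attached to C4 first and then moved to C3 by a 1,2-shift, which also places oxygen on C4, where the target has its carbonyl group.

**Logic of the disconnections**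

16 to 15. Bonds cut: seven O–CH2Ph bonds and C8–Br. Every phenol must be masked while C4 is cationic or being oxidised, and C8 must be blocked. One reductive operation removes both kinds of group. The gain is a neutral, non-oxidisable precursor. The demand is near-neutral, buffered hydrogenolysis, because C2 and C2'' are labile from here on.

15 to 14. Bond cut: the π bond of C4=O, so C4 returns to a carbinol. The carbonyl group is what makes H-3 acidic and ring C base-labile, so it is installed last. The gain is an upper unit that is a flavan and is inert to base. The demand is a neutral oxidation of a hindered benzylic alcohol.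

14 to 12 (key). Bonds cut: C3–C8'' and C4–O. Bonds restored: C4–C8'' and C3–O. The cut turns the polarity-mismatched, hindered C3–C8'' bond into a C4–C8'' bond, which joins a natural electrophile to a natural nucleophile. The gain is that C3 follows from the carbinol stereocentre by stereospecific inversion, so no catalyst or auxiliary is needed for C2/C3. The demand is that ring D and the leaving group be trans-diaxial (2,3-cis-3,4-trans), and that ring D migrate faster than H-2 is lost. In one sentence: a solvolytic 1,2-shift of ring D from C4 to C3 in 12.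

12 to 11. Bond cut: O–S of the sulfonate. This separates activation from ionisation. The demand is sulfonylation of the only free hydroxyl group without base damage to ring F.

11 to 9 + 10. Bond cut: C2''–C1'''. Ring E is added last to a flat chromone, so C2'' is set by a catalyst at a stage where the upper unit tolerates the conditions. The gain is one stereocentre and one aryl group fewer. The demand is catalyst control over a substrate with a large C8'' substituent.

9 to 7. Bonds cut: O1''–C2'' and C2''=C3'' (removal of the one-carbon unit C2''). Only one phenol is free, so ring F can close only towards C8a'', which fixes the 8''-substitution pattern. The demand is a mild acid closure that leaves C4–C8'' intact.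

7 to 4 + 6. Bond cut: C4–C8''. This is the proanthocyanidin-type union. The gain is two simple fragments. The demand is attack anti to the axial 3-OH, at the ring carbon of 6 ortho to its free hydroxyl group, without self-alkylation of the electrophile.

4 to 3 to 2 to 1. Bonds cut: C8–Br, C4–O, four O–benzyl. C2 and the 3-carbinol come from the chiral pool.

6 to 5. Bonds cut: two O–benzyl. The chelated hydroxyl group stays free.

**Other disconnections considered**

Alternative 1: (the first that comes to mind) cut C3–C8'' between two complete flavonoid halves.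
- Forward key step: Suzuki coupling of the 3-iodoflavone A1 with the flavanone 8-boronate A2 to give the flavone–flavanone A3, followed by reduction of C2=C3. At the flavanone level the equivalent is a palladium-catalysed enolate arylation.
- Loss of stereocentres: A3 has lost both upper stereocentres. Restoring them would need an enantioselective reduction of a tetrasubstituted, doubly arylated vinylogous ester beside a more reactive ketone, and the structure offers no control element for that.
- Coupling partners: the coupling joins a carbon flanked by two oxygens, which is prone to protodeboronation, to a carbon flanked by a carbonyl and an aryl group.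
- Enolate variant: it needs strong base, which opens rings C and F and erases C2 and C2''.
- Why the chosen plan is preferred: it makes the inter-unit bond while the upper ring is not base-labile, and it takes C2 from the chiral pool.

Alternative 2: cut O1–C2 and C3–C4 of ring C.
- Forward key step: the ortho-quinone methide released from the benzylic alcohol A5 adds in a [4+2] sense to the (E)-stilbene A4 to give the 3-arylflavan A6. C4 is then oxidised in two stages.
- Attraction: the hindered bond is already present as an aryl–vinyl bond, and the E geometry gives the trans pair.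
- Regiochemistry: the methide carbon must bond to the carbon that carries ring D and leave charge next to ring B. Ring D has three ortho/para oxygens and stabilises an adjacent cation at least as well as ring B with one para oxygen, so the orientation is in doubt.
- Other weaknesses: the di-ortho-substituted stilbene is a poor partner compared with self-reaction of the methide. The absolute sense would depend on a catalyst that must distinguish the faces of an alkene with no binding group. C4 arrives as CH2.
- Why the chosen plan is preferred: it has no regiochemical ambiguity and delivers C4 already oxygenated.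

Alternative 3: cut C3–C8'' in the biosynthetic sense.
- Forward key step: one-electron oxidation of the chalcone A7 and of (R)-naringenin A8, coupling of the chalcone α-carbon radical with C8'', and closure of the resulting ring B quinone methide A9 by the 2'-hydroxyl group at C2.
- Site of oxidation: the catechol is the most easily oxidised site and leads towards an ortho-quinone.
- Coupling selectivity: spin density in both radicals is spread over several carbons and oxygens. Cross- versus homo-coupling and C8'' versus C6'' are therefore uncontrolled.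
- Ring closure and configuration: A9 can be closed by 7''-OH to a five-membered ring as readily as by the ring A hydroxyl group, and nothing fixes the absolute configuration.
- Why the chosen plan is preferred: it keeps the ionic equivalent of this polarity (ring D as nucleophile) but under full regio- and stereocontrol.

Key step: step 9

Remark: 1 is the 2S,3S enantiomer, (+)-epicatechin. It is taken as a catalogue compound and is also the C2 epimer of (+)-catechin. α and β refer to the usual flavonoid drawing (ring A left, O1 on top), with β towards the viewer.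

**Steps**

Step 1
Reactants: 1 (+)-epicatechin
Product: 2 5,7,3',4'-tetra-O-benzyl-(+)-epicatechin (2S,3S)
Conditions: BnBr (4.2 equiv), K2CO3, DMF, 0 °C to rt
Reagents that add atoms: benzyl bromide, BrCc1ccccc1
Why: Williamson etherification of the four phenols; K2CO3 does not deprotonate the aliphatic 3-OH, and rapid capping of the 4'-phenoxide at low temperature should prevent C2 epimerisation through a ring B quinone methide, so both stereocentres of 1 are carried over.

Step 2
Reactants: 2 tetra-O-benzyl-(+)-epicatechin
Product: 3 4α-(2-ethoxyethoxy) derivative (2S,3S,4R; 2,3-cis-3,4-trans)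
Conditions: DDQ (1.5 equiv), 2-ethoxyethanol (5 equiv), CH2Cl2, rt
Reagents that add atoms: 2-ethoxyethanol, CCOCCO
Why: DDQ benzylic oxidation by hydride abstraction from C4, the position activated by the three oxygens of ring A; the alcohol adds anti to the axial 3β-OH, and the benzyl ether CH2 groups are much less activated.

Step 3
Reactants: 3 4α-(2-ethoxyethoxy)flavan-3-ol
Product: 4 8-bromo-4α-(2-ethoxyethoxy)flavan-3-ol (2S,3S,4R)
Conditions: NBS (1.0 equiv), CH2Cl2, −78 to −20 °C
Reagents that add atoms: N-bromosuccinimide, O=C1CCC(=O)N1Br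
Why: Electrophilic aromatic bromination at C8, the most nucleophilic and least shielded carbon of ring A; the bromine blocks the site through which the electrophile and its products would self-alkylate in steps 5 and 9, and it leaves in step 11.

Step 4
Reactants: 5 2,4,6-trihydroxyacetophenone
Product: 6 1-[2,4-bis(benzyloxy)-6-hydroxyphenyl]ethanone
Conditions: BnBr (2.1 equiv), K2CO3, DMF, rt
Reagents that add atoms: benzyl bromide, BrCc1ccccc1
Why: Williamson etherification that stops at the dibenzyl ether, because the last hydroxyl group is hydrogen-bonded to the acetyl carbonyl and is the least reactive.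

Step 5
Reactants: 4 8-bromo-4α-(2-ethoxyethoxy)flavan-3-ol; 6 1-[2,4-bis(benzyloxy)-6-hydroxyphenyl]ethanone (3 equiv)
Product: 7 4α-(3-acetyl-4,6-bis(benzyloxy)-2-hydroxyphenyl)flavan-3-ol (2S,3S,4R; 2,3-cis-3,4-trans)
Conditions: BF3·OEt2 (0.3 equiv), CH2Cl2, −40 to 0 °C
Reagents that add atoms: none
Why: Friedel–Crafts alkylation after ionisation at C4 (the proanthocyanidin-type interflavan bond formation), probably through reversible O-alkylation of the free phenol and O-to-C shift as in aryl C-glycoside synthesis with this same acetophenone. The carbon ortho to the free OH is both the less hindered and the phenol-directed site, and attack anti to the axial 3β-OH sets C4 with ring D α and axial.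

Step 6
Reactants: 7 4α-(acetylhydroxyaryl)flavan-3-ol
Product: 9 8-(flavan-4α-yl)-5,7-bis(benzyloxy)chromone (2S,3S,4R), via enaminone 8 (not isolated)
Conditions: Me2NCH(OMe)2 (5 equiv), toluene, 90 °C; evaporate; AcOH/CH2Cl2 (1:4), 40 °C
Reagents that add atoms: N,N-dimethylformamide dimethyl acetal, COC(OC)N(C)C
Why: Standard chromone synthesis: condensation at the acetyl CH3 to the enaminone, then acid-induced addition of the only free phenol and loss of dimethylamine, so ring F can form only on the C8a'' side. The acyl-deactivated ring D resists the ipso protonation that would cleave C4–C8''.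

Step 7
Reactants: 9 8-(flavan-4α-yl)chromone; 10 4-(benzyloxy)phenylboronic acid (3 equiv)
Product: 11 8''-(flavan-4α-yl)-(2''R)-flavanone (2S,3S,4R,2''R)
Conditions: [Rh(OH)(cod)]2 (2.5 mol %), (R)-2,2'-bis[bis(3,4,5-trifluorophenyl)phosphino]-6,6'-dimethoxybiphenyl (5.5 mol %), CH2Cl2/H2O (10:1), 25 °C
Reagents that add atoms: none
Why: Hayashi–Miyaura asymmetric 1,4-addition of an arylboronic acid to a chromone, run without added base so that the flavanone formed does not reopen. C2'' is set by the ligand: by the correlation (S)-biaryl bisphosphine to (S)-3-arylcycloalkanone, which maps onto (S)-flavanone, the (R)-ligand should give 2''R, and the antipode is available if the sense proves opposite. The aryl bromide and the secondary alcohol are inert to the rhodium catalyst.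

Step 8
Reactants: 11 8''-(flavan-4α-yl)-(2''R)-flavanone
Product: 12 3β-O-methanesulfonate of 11 (2S,3S,4R,2''R)
Conditions: MsCl (2 equiv), Et3N (3 equiv), CH2Cl2, −20 to 0 °C
Reagents that add atoms: methanesulfonyl chloride, CS(=O)(=O)Cl
Why: Sulfonylation of the only hydroxyl group with retention at C3; in a non-ionising solvent at low temperature the mesylate should be isolable, and brief exposure to Et3N in the cold does not open ring F.

Step 9
Reactants: 12 3β-mesylate
Product: 14 3α-(flavanon-8''-yl)flavan-4β-ol (2R,3R,4R,2''R; 2,3-trans-3,4-trans), via phenonium ion 13 (not isolated)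
Conditions: (CF3)2CHOH/CH2Cl2 (1:1), H2O (20 equiv), 2,6-lutidine (1.2 equiv), 0 to 35 °C
Reagents that add atoms: water, O
Why: Ionisation of the axial 3β-mesylate is assisted by ring D, which is axial on the opposite (α) face of C4 and therefore antiperiplanar to C3–O; C8'' bonds to C3 from the rear as mesylate leaves (Ar1-3 participation) and gives the spirocyclopropyl arenium ion 13, whose charge rests on the oxygen-bearing carbons C5'', C7'' and C8a''. The bridge opens at C4, because only there is the charge taken over by ring A (O1 and 5-O ortho, 7-O para), and water adds to C4 from the β face; the sum is a Wagner–Meerwein 1,2-aryl shift that breaks C4–C8'' and C3–O and makes C3–C8'' and C4–O. The closest known reactions are the solvolytic phenonium shift of 3-aryl-2-butyl sulfonates and the C2-to-C3 migration of ring B in 2,3-trans-flavan-3-yl sulfonates. No ring of the target is closed; the only closure is the transient 3-exo spirocyclisation, which is undone in the same step. C3 is set by inversion: ring D stays on the α face that it occupied at C4, so it ends trans to ring B (β, from 1) and equatorial, and any cis isomer would be corrected by enolisation in 15 because trans is the stable form. C4 is expected β (anti opening) but is destroyed in step 10, so its control is not needed. The step needs migration of ring D instead of ring B or H-2, opening at C4 instead of C3, and capture by water instead of proton loss: the 2,3-cis arrangement keeps ring B gauche to the leaving group, the non-basic ionising medium disfavours removal or shift of the antiperiplanar H-2, attack of water at C3 would only return 11, and excess water with a hindered buffer should outrun loss of H-3. The bromine at C8 and the acyl group on ring D keep both phloroglucinol rings from intercepting the cationic C4.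

Step 10
Reactants: 14 3α-arylflavan-4β-ol
Product: 15 hepta-O-benzyl-8-bromo-biflavanone (2R,3S,2''R)
Conditions: Dess–Martin periodinane (1.5 equiv), CH2Cl2, 0 °C to rt
Reagents that add atoms: none
Why: Dess–Martin oxidation of the only free hydroxyl group under neutral to weakly acidic conditions, which cannot open rings C and F. H-3 becomes acidic only now, and the diequatorial trans arrangement already present is the thermodynamic one.

Step 11
Reactants: 15 hepta-O-benzyl-8-bromo-biflavanone
Product: 16 target biflavanone (2R,3S,2''R)
Conditions: H2 (1 atm), Pd(OH)2/C, NaOAc (1.2 equiv), THF/MeOH (1:1), rt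
Reagents that add atoms: none
Why: Hydrogenolysis of seven benzyl ethers and hydrodebromination at C8 in one operation. The acetate buffer takes up HBr without creating a medium basic enough for retro-oxa-Michael opening, and the two aryl ketones become chelated by 5-OH and 5''-OH and resist reduction.

**Compound list**

1 | (+)-epicatechin, (2S,3S)-2-(3,4-dihydroxyphenyl)chroman-3,5,7-triol | O[C@H]1Cc2c(O)cc(O)cc2O[C@H]1c1ccc(O)c(O)c1 | starting material

2 | (2S,3S)-5,7-bis(benzyloxy)-2-[3,4-bis(benzyloxy)phenyl]chroman-3-ol | O[C@H]1Cc2c(OCc3ccccc3)cc(OCc3ccccc3)cc2O[C@H]1c1ccc(OCc2ccccc2)c(OCc2ccccc2)c1 | intermediate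

3 | (2S,3S,4R)-5,7-bis(benzyloxy)-2-[3,4-bis(benzyloxy)phenyl]-4-(2-ethoxyethoxy)chroman-3-ol | O[C@H]1[C@H](OCCOCC)c2c(OCc3ccccc3)cc(OCc3ccccc3)cc2O[C@H]1c1ccc(OCc2ccccc2)c(OCc2ccccc2)c1 | intermediate

4 | (2S,3S,4R)-5,7-bis(benzyloxy)-2-[3,4-bis(benzyloxy)phenyl]-8-bromo-4-(2-ethoxyethoxy)chroman-3-ol | O[C@H]1[C@H](OCCOCC)c2c(OCc3ccccc3)cc(OCc3ccccc3)c(Br)c2O[C@H]1c1ccc(OCc2ccccc2)c(OCc2ccccc2)c1 | intermediate

5 | 2,4,6-trihydroxyacetophenone | CC(=O)c1c(O)cc(O)cc1O | starting material

6 | 1-[2,4-bis(benzyloxy)-6-hydroxyphenyl]ethanone | CC(=O)c1c(O)cc(OCc2ccccc2)cc1OCc1ccccc1 | intermediate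

7 | 1-{4,6-bis(benzyloxy)-3-[(2S,3S,4R)-5,7-bis(benzyloxy)-2-[3,4-bis(benzyloxy)phenyl]-8-bromo-3-hydroxychroman-4-yl]-2-hydroxyphenyl}ethanone | O[C@H]1[C@H](c2c(O)c(C(C)=O)c(OCc3ccccc3)cc2OCc2ccccc2)c2c(OCc3ccccc3)cc(OCc3ccccc3)c(Br)c2O[C@H]1c1ccc(OCc2ccccc2)c(OCc2ccccc2)c1 | intermediate

8 | (E)-3-(dimethylamino)prop-2-en-1-one analogue of 7 (enaminone in place of the acetyl group) | O[C@H]1[C@H](c2c(O)c(C(=O)/C=C/N(C)C)c(OCc3ccccc3)cc2OCc2ccccc2)c2c(OCc3ccccc3)cc(OCc3ccccc3)c(Br)c2O[C@H]1c1ccc(OCc2ccccc2)c(OCc2ccccc2)c1 | intermediate (not isolated)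

9 | 5,7-bis(benzyloxy)-8-[(2S,3S,4R)-5,7-bis(benzyloxy)-2-[3,4-bis(benzyloxy)phenyl]-8-bromo-3-hydroxychroman-4-yl]-4H-chromen-4-one | O[C@H]1[C@H](c2c(OCc3ccccc3)cc(OCc3ccccc3)c3c2occc3=O)c2c(OCc3ccccc3)cc(OCc3ccccc3)c(Br)c2O[C@H]1c1ccc(OCc2ccccc2)c(OCc2ccccc2)c1 | intermediate

10 | 4-(benzyloxy)phenylboronic acid | OB(O)c1ccc(OCc2ccccc2)cc1 | starting material

11 | (2R)-5,7-bis(benzyloxy)-2-[4-(benzyloxy)phenyl]-8-[(2S,3S,4R)-5,7-bis(benzyloxy)-2-[3,4-bis(benzyloxy)phenyl]-8-bromo-3-hydroxychroman-4-yl]chroman-4-one | O[C@H]1[C@H](c2c(OCc3ccccc3)cc(OCc3ccccc3)c3c2O[C@@H](c2ccc(OCc4ccccc4)cc2)CC3=O)c2c(OCc3ccccc3)cc(OCc3ccccc3)c(Br)c2O[C@H]1c1ccc(OCc2ccccc2)c(OCc2ccccc2)c1 | intermediate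

12 | 3-O-methanesulfonate of 11 (2S,3S,4R,2''R) | CS(=O)(=O)O[C@H]1[C@H](c2c(OCc3ccccc3)cc(OCc3ccccc3)c3c2O[C@@H](c2ccc(OCc4ccccc4)cc2)CC3=O)c2c(OCc3ccccc3)cc(OCc3ccccc3)c(Br)c2O[C@H]1c1ccc(OCc2ccccc2)c(OCc2ccccc2)c1 | intermediate

13 | phenonium ion: C8'' spiro-bridging C3 and C4 on the α face, drawn with the charge on the 5''-benzyloxy oxygen (mesylate counter-ion; spiro centre undefined) | O=C1C[C@H](c2ccc(OCc3ccccc3)cc2)OC2=C1C(=[O+]Cc1ccccc1)C=C(OCc1ccccc1)C21[C@@H]2c3c(OCc4ccccc4)cc(OCc4ccccc4)c(Br)c3O[C@@H](c3ccc(OCc4ccccc4)c(OCc4ccccc4)c3)[C@H]12 | intermediate (not isolated)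

14 | (2R)-5,7-bis(benzyloxy)-2-[4-(benzyloxy)phenyl]-8-[(2R,3R,4R)-5,7-bis(benzyloxy)-2-[3,4-bis(benzyloxy)phenyl]-8-bromo-4-hydroxychroman-3-yl]chroman-4-one | O=C1C[C@H](c2ccc(OCc3ccccc3)cc2)Oc2c1c(OCc1ccccc1)cc(OCc1ccccc1)c2[C@@H]1[C@@H](O)c2c(OCc3ccccc3)cc(OCc3ccccc3)c(Br)c2O[C@H]1c1ccc(OCc2ccccc2)c(OCc2ccccc2)c1 | intermediate

15 | (2R)-5,7-bis(benzyloxy)-2-[4-(benzyloxy)phenyl]-8-[(2R,3S)-5,7-bis(benzyloxy)-2-[3,4-bis(benzyloxy)phenyl]-8-bromo-4-oxochroman-3-yl]chroman-4-one | O=C1C[C@H](c2ccc(OCc3ccccc3)cc2)Oc2c1c(OCc1ccccc1)cc(OCc1ccccc1)c2[C@@H]1C(=O)c2c(OCc3ccccc3)cc(OCc3ccccc3)c(Br)c2O[C@H]1c1ccc(OCc2ccccc2)c(OCc2ccccc2)c1 | intermediate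

16 | (2R)-8-[(2R,3S)-2-(3,4-dihydroxyphenyl)-5,7-dihydroxy-4-oxochroman-3-yl]-5,7-dihydroxy-2-(4-hydroxyphenyl)chroman-4-one (CNP0105436.3) | O=C1C[C@H](c2ccc(O)cc2)Oc2c1c(O)cc(O)c2[C@@H]1C(=O)c2c(O)cc(O)cc2O[C@H]1c1ccc(O)c(O)c1 | target

**Step count and risk**

Total step count: 11. Longest linear sequence: 10 (steps 1, 2, 3, 5, 6, 7, 8, 9, 10, 11, from 1 to 16).

Origin of the stereocentres:
- C2 comes from 1 and is never touched.
- C3 is set in step 9 by inversion and is held by thermodynamics from 15 on.
- C2'' is set in step 7 by the ligand.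

**Least certain steps**

Step 9 (key step).
- What may go wrong: removal or 1,2-shift of H-2, which is antiperiplanar to the mesylate just as ring D is, may outrun aryl participation. After the shift, two processes may compete with water: loss of H-3 from the cationic C4, and capture of C4 by the oxygen of the 7''-benzyloxy group with loss of benzyl (a pterocarpan-type closure).
- Fallback: the same transposition is run through a radical instead of a cation, which removes hydride shift, proton loss and oxygen participation as pathways. It sets out from 11. 1,1'-Thiocarbonyldiimidazole and DMAP in warm toluene give the 3-O-(imidazol-1-ylthiocarbonyl) derivative F1. Slow addition of (Me3Si)3SiH and AIBN in toluene at 90 °C (Barton–McCombie conditions at low hydride concentration, under which the thiocarbonyl group reacts far faster than the aryl bromide) generates the C3 radical. This radical undergoes the neophyl-type 1,2-aryl migration on the α face to the ring A benzylic C4 radical and is then reduced to the 2,3-trans-3-arylflavan F2. DDQ and water in CH2Cl2 (the reaction type of step 2) oxygenate C4, and the route is rejoined at 14.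

Step 5.
- What may go wrong: ring D of 6 is deactivated by its acetyl group, so capture of the cationic C4 may be slow. Self-alkylation at the still open C6 of ring A, or attack at the ring carbon of 6 para to the hydroxyl group, may then intervene.
- Fallback: the acyl group is introduced after the C–C bond instead of before it. It sets out from 4. Commercial 3,5-bis(benzyloxy)phenol, a far better nucleophile, is alkylated under BF3·OEt2 catalysis ortho to its hydroxyl group to give the 4α-(2-hydroxy-4,6-bis(benzyloxy)phenyl)flavan-3-ol F3. Ac2O with BF3·OEt2 then acetylates the remaining carbon ortho to the phenol (chelation-directed Friedel–Crafts acylation) and also O3, giving the C-acetyl 3-O-acetate F4. K2CO3 in MeOH removes the ester, and the route is rejoined at 7.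

Step 7.
- What may go wrong: the large chiral C8'' substituent may slow insertion into the aryl–rhodium bond until protodeboronation of 10 dominates. It may also oppose the facial preference of the ligand.
- Fallback: C2'' is obtained by equilibration and separation instead of catalysis, which is possible because the upper unit is still a base-inert flavan. It sets out from 7. Claisen–Schmidt condensation with commercial 4-(benzyloxy)benzaldehyde (KOH, EtOH/THF) gives the (E)-2'-hydroxychalcone F5. NaOAc in hot EtOH closes ring F to 11 and its (2''S) epimer F6, which are diastereomers and should be separable on silica. F6 is returned to the same equilibration, and the route is rejoined at 11.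

Step 11.
- What may go wrong: hydrogenolysis of the benzylic C2–O1 or C2''–O1'' bonds (ring opening to dihydrochalcones) on prolonged exposure, incomplete cleavage of C–Br, or epimerisation by ring opening once 4'-OH and 4'''-OH are free.
- Fallback: the benzyl ethers are removed by a Lewis acid and palladium is used only briefly. It sets out from 15. BCl3 with pentamethylbenzene as cation scavenger in CH2Cl2 at −78 °C gives the 8-bromo heptaphenol F7. A short hydrogenation (H2, Pd/C, NaOAc, MeOH), which has to cleave only the C–Br bond, leads to 16.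

**Further compounds**

F1 | step 9 | 3-O-(imidazol-1-ylthiocarbonyl) derivative of 11 (2,3-cis-3,4-trans, 2''R) | S=C(n1ccnc1)O[C@H]1[C@H](c2c(OCc3ccccc3)cc(OCc3ccccc3)c3c2O[C@@H](c2ccc(OCc4ccccc4)cc2)CC3=O)c2c(OCc3ccccc3)cc(OCc3ccccc3)c(Br)c2O[C@H]1c1ccc(OCc2ccccc2)c(OCc2ccccc2)c1

F2 | step 9 | 2,3-trans-3α-(flavanon-8''-yl)-8-bromoflavan, the C4H2 analogue of 14 (2R,3S,2''R) | O=C1C[C@H](c2ccc(OCc3ccccc3)cc2)Oc2c1c(OCc1ccccc1)cc(OCc1ccccc1)c2[C@@H]1Cc2c(OCc3ccccc3)cc(OCc3ccccc3)c(Br)c2O[C@H]1c1ccc(OCc2ccccc2)c(OCc2ccccc2)c1

F3 | step 5 | (2S,3S,4R)-5,7-bis(benzyloxy)-4-[2,4-bis(benzyloxy)-6-hydroxyphenyl]-2-[3,4-bis(benzyloxy)phenyl]-8-bromochroman-3-ol (2,3-cis-3,4-trans) | O[C@H]1[C@H](c2c(O)cc(OCc3ccccc3)cc2OCc2ccccc2)c2c(OCc3ccccc3)cc(OCc3ccccc3)c(Br)c2O[C@H]1c1ccc(OCc2ccccc2)c(OCc2ccccc2)c1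

F4 | step 5 | 3-O-acetate of 7 | CC(=O)O[C@H]1[C@H](c2c(O)c(C(C)=O)c(OCc3ccccc3)cc2OCc2ccccc2)c2c(OCc3ccccc3)cc(OCc3ccccc3)c(Br)c2O[C@H]1c1ccc(OCc2ccccc2)c(OCc2ccccc2)c1

F5 | step 7 | (E)-chalcone from 7 and 4-(benzyloxy)benzaldehyde | O[C@H]1[C@H](c2c(O)c(C(=O)/C=C/c3ccc(OCc4ccccc4)cc3)c(OCc3ccccc3)cc2OCc2ccccc2)c2c(OCc3ccccc3)cc(OCc3ccccc3)c(Br)c2O[C@H]1c1ccc(OCc2ccccc2)c(OCc2ccccc2)c1

F6 | step 7 | (2''S) epimer of 11 | O[C@H]1[C@H](c2c(OCc3ccccc3)cc(OCc3ccccc3)c3c2O[C@H](c2ccc(OCc4ccccc4)cc2)CC3=O)c2c(OCc3ccccc3)cc(OCc3ccccc3)c(Br)c2O[C@H]1c1ccc(OCc2ccccc2)c(OCc2ccccc2)c1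

F7 | step 11 | 8-bromo derivative of 16 (2R,3S,2''R) | O=C1C[C@H](c2ccc(O)cc2)Oc2c1c(O)cc(O)c2[C@@H]1C(=O)c2c(O)cc(O)c(Br)c2O[C@H]1c1ccc(O)c(O)c1

A1 | alternative 1 | 5,7-bis(benzyloxy)-2-[3,4-bis(benzyloxy)phenyl]-3-iodo-4H-chromen-4-one | O=c1c(I)c(-c2ccc(OCc3ccccc3)c(OCc3ccccc3)c2)oc2cc(OCc3ccccc3)cc(OCc3ccccc3)c12

A2 | alternative 1 | (2R)-5,7-bis(benzyloxy)-2-[4-(benzyloxy)phenyl]-8-(4,4,5,5-tetramethyl-1,3,2-dioxaborolan-2-yl)chroman-4-one | O=C1C[C@H](c2ccc(OCc3ccccc3)cc2)Oc2c1c(OCc1ccccc1)cc(OCc1ccccc1)c2B1OC(C)(C)C(C)(C)O1

A3 | alternative 1 | hepta-O-benzyl 3,8''-linked flavone–(2''R)-flavanone | O=C1C[C@H](c2ccc(OCc3ccccc3)cc2)Oc2c1c(OCc1ccccc1)cc(OCc1ccccc1)c2-c1c(-c2ccc(OCc3ccccc3)c(OCc3ccccc3)c2)oc2cc(OCc3ccccc3)cc(OCc3ccccc3)c2c1=O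

A4 | alternative 2 | (2R)-5,7-bis(benzyloxy)-2-[4-(benzyloxy)phenyl]-8-[(E)-2-[3,4-bis(benzyloxy)phenyl]ethenyl]chroman-4-one | O=C1C[C@H](c2ccc(OCc3ccccc3)cc2)Oc2c1c(OCc1ccccc1)cc(OCc1ccccc1)c2/C=C/c1ccc(OCc2ccccc2)c(OCc2ccccc2)c1

A5 | alternative 2 | 3,5-bis(benzyloxy)-2-(hydroxymethyl)phenol | OCc1c(O)cc(OCc2ccccc2)cc1OCc1ccccc1

A6 | alternative 2 | hepta-O-benzyl 2,3-trans-3-(flavanon-8''-yl)flavan (2R,3S,2''R) | O=C1C[C@H](c2ccc(OCc3ccccc3)cc2)Oc2c1c(OCc1ccccc1)cc(OCc1ccccc1)c2[C@@H]1Cc2c(OCc3ccccc3)cc(OCc3ccccc3)cc2O[C@H]1c1ccc(OCc2ccccc2)c(OCc2ccccc2)c1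

A7 | alternative 3 | (E)-2',4',6',3,4-pentahydroxychalcone | O=C(/C=C/c1ccc(O)c(O)c1)c1c(O)cc(O)cc1O

A8 | alternative 3 | (2R)-naringenin | O=C1C[C@H](c2ccc(O)cc2)Oc2cc(O)cc(O)c12

A9 | alternative 3 | ring B quinone methide after α-carbon-to-C8'' coupling (C3 and the exocyclic alkene undefined, 2''R) | O=C1C=CC(=CC(C(=O)c2c(O)cc(O)cc2O)c2c(O)cc(O)c3c2O[C@@H](c2ccc(O)cc2)CC3=O)C=C1O
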